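The route takes the 8-methylchroman-6-ol apart at C8a–C4a, C5–C6 and C6–C7. Its benzene ring is a hydroquinone monoether: the ring oxygen O1 on C8a sits para to the C6 hydroxyl and is tied back to C4a through C2–C3–C4. That is the pattern an oxygen-tethered alkenylcarbene/alkyne/CO benzannulation produces, so one thermal step on a chromium isopropenyl carbene should forge the arene and the dihydropyran together. The precursor carries, as its alkoxy group, the (R)-linalool-derived tertiary carbinol with a butynyl arm, so C2 is set before the key step. The C6'–C12' segment with C8' is then joined at C5' as a bis-sulfone.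

Key step: step 8

Remarks and assumptions:
- Side-chain atoms are numbered C1'–C12' outward from C2.
- (R)-(−)-linalool of high enantiomeric purity is assumed.
- The C9' carbinol centre is carried as an epimer mixture from step 13 to step 16, because step 17 removes it.
- In step 12 the catalyst enantiomer is chosen by analogy with the usual facial preference of diarylprolinol silyl ether enamines, so that C8' is (S).
- Chromium carbonyls are written in formal Cr=C=O notation, and the η6 complex 15 as two fragments.

Step 1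
Reactants: 1 (R)-(−)-linalool
Product: 2 (R)-triethyl[(3,7-dimethylocta-1,6-dien-3-yl)oxy]silane
Conditions: TESOTf, 2,6-lutidine, CH2Cl2, −78→0 °C
Reagents that add atoms: triethylsilyl trifluoromethanesulfonate, CC[Si](CC)(CC)OS(=O)(=O)C(F)(F)F
Why: Triflate-mediated O-silylation masks the tertiary allylic carbinol, which as a free alkoxide in step 4 would displace the γ-tosylate and close an oxetane; the stereocentre is not touched.

Step 2
Reactants: 2 (R)-triethyl[(3,7-dimethylocta-1,6-dien-3-yl)oxy]silane
Product: 4 (3R)-3,7-dimethyl-3-(triethylsilyloxy)oct-6-en-1-ol, via B-alkyl-9-BBN adduct 3 (not isolated)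
Conditions: 9-BBN, THF, 0 °C→rt; then NaOH, H2O2, 0 °C→rt
Reagents that add atoms: hydrogen peroxide, OO
Why: Anti-Markovnikov hydroboration–oxidation with the bulky borane selects the monosubstituted vinyl group over the trisubstituted alkene and puts the hydroxyl on the carbon that becomes C4.

Step 3
Reactants: 4 (3R)-3,7-dimethyl-3-(triethylsilyloxy)oct-6-en-1-ol
Product: 5 (3R)-3,7-dimethyl-3-(triethylsilyloxy)oct-6-en-1-yl 4-methylbenzenesulfonate
Conditions: TsCl, Et3N, DMAP (cat.), CH2Cl2, 0 °C→rt
Reagents that add atoms: p-toluenesulfonyl chloride, Cc1ccc(cc1)S(Cl)(=O)=O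
Why: Tosylation of the unhindered primary alcohol is routine, and the tertiary silyl ether and the alkene are inert.

Step 4
Reactants: 5 (3R)-3,7-dimethyl-3-(triethylsilyloxy)oct-6-en-1-yl 4-methylbenzenesulfonate
Product: 6 (R)-triethyl[(5,9-dimethyldec-8-en-1-yn-5-yl)oxy]silane
Conditions: LiC≡CH·H2NCH2CH2NH2, DMSO, rt
Reagents that add atoms: lithium acetylide–ethylenediamine complex, [Li+].[C-]#C.NCCN
Why: SN2 alkylation of acetylide by a primary tosylate adds the two alkyne carbons (future C4a and C5) and leaves the terminal C–H needed for an unsubstituted C5.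

Step 5
Reactants: 6 (R)-triethyl[(5,9-dimethyldec-8-en-1-yn-5-yl)oxy]silane
Product: 7 (R)-5,9-dimethyldec-8-en-1-yn-5-ol
Conditions: TBAF, THF, rt→40 °C
Reagents that add atoms: none
Why: Fluoride desilylation frees the tertiary hydroxyl without acid, so the carbinol cannot ionise or add to the trisubstituted alkene.

Step 6
Reactants: 8 2-bromopropene; 9 chromium hexacarbonyl
Product: 12 tetramethylammonium pentacarbonyl(1-oxido-2-methylprop-2-enylidene)chromate, via isopropenyllithium 10 (not isolated), via lithium acylchromate 11 (not isolated)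
Conditions: t-BuLi (2 equiv), Et2O, −78 °C; Cr(CO)6, Et2O, 0 °C→rt; then Me4NBr, H2O
Reagents that add atoms: tetramethylammonium bromide, C[N+](C)(C)C.[Br-]
Why: This is the Fischer acylmetalate synthesis (Br/Li exchange, addition of the alkenyllithium to a CO ligand), and cation metathesis gives a salt that can be purified and weighed before the delicate exchange.

Step 7
Reactants: 12 tetramethylammonium pentacarbonyl(1-oxido-2-methylprop-2-enylidene)chromate; 7 (R)-5,9-dimethyldec-8-en-1-yn-5-ol
Product: 14 pentacarbonyl{isopropenyl[(R)-5,9-dimethyldec-8-en-1-yn-5-yloxy]carbene}chromium(0), via pivaloyloxycarbene complex 13 (not isolated)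
Conditions: 12 (2.5 equiv), t-BuCOCl, CH2Cl2, −40 °C; then 7, −40→0 °C; cold SiO2 filtration under Ar
Reagents that add atoms: none
Why: Proposed new method: O-acylation of the acylchromate gives the mixed-anhydride-like carbene 13, whose carbene carbon should undergo addition–elimination by the hydroxyl of 7 with loss of pivalate; the closest known reaction type is this same acyloxycarbene alcoholysis with primary and hindered secondary alcohols, and the slower tertiary carbinol is met with excess 13 and a pivaloyl group that resists attack at the acyl carbon and decays less readily than acetyl.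

Step 8
Reactants: 14 pentacarbonyl{isopropenyl[(R)-5,9-dimethyldec-8-en-1-yn-5-yloxy]carbene}chromium(0)
Product: 16 (R)-2,8-dimethyl-2-(4-methylpent-3-en-1-yl)chroman-6-ol, via tricarbonylchromium arene complex 15 (not isolated)
Conditions: THF (0.01 M), 60 °C, Ar; then air, daylight, Et2O, rt
Reagents that add atoms: none
Why: Heating should dissociate one CO from 14, after which the pendant alkyne inserts into the Cr=C bond with its internal carbon (C4a) becoming bonded to the carbene carbon (C8a); a carbonyl ligand then migrates onto the new carbene carbon C5 to give a chromium-bound dienylketene (ketene carbon = C6) that closes through C6–C7 bond formation onto the isopropenyl CH2 and enolises to the phenol, first held as Cr(CO)3 complex 15 and then released by air and light without oxidising the hydroquinone monoether. The closest known reaction type is the intramolecular Dötz benzannulation of alkenyl(alkynyloxy)carbene chromium complexes, of which the tertiary alkoxy tether is the one untested feature. The dihydropyran closes in the insertion event as a six-membered ring (O1, C2, C3, C4, C4a, C8a) with C5 left exocyclic, and the benzene ring closes by 6π-electrocyclisation of the dienylketene followed by tautomerisation. No stereocentre is formed, and C2, a fully substituted carbon with no epimerisable bond, is carried over from linalool as (R). The needed regiochemistry (tether carbon at C4a and CH at C5, the reverse of what an untethered terminal alkyne gives) is enforced by the O1–C2–C3–C4 tether, while phenol formation over four- and five-membered-ring by-products is favoured by the alkenyl chromium carbene in THF and dilution keeps the insertion intramolecular. The isopropenyl group supplies C8 with its methyl and an unsubstituted C7, and the geminal substitution at C2 should assist ring closure.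

Step 9
Reactants: 16 (R)-2,8-dimethyl-2-(4-methylpent-3-en-1-yl)chroman-6-ol
Product: 17 triisopropyl{[(2R)-2,8-dimethyl-2-(4-methylpent-3-en-1-yl)chroman-6-yl]oxy}silane
Conditions: TIPSCl, imidazole, DMF, rt
Reagents that add atoms: triisopropylsilyl chloride, CC(C)[Si](Cl)(C(C)C)C(C)C
Why: Imidazole-promoted silylation of the unhindered phenol protects the oxidation-prone hydroquinone monoether, and TIPS is robust toward the base and dissolving-metal conditions ahead.

Step 10
Reactants: 17 triisopropyl{[(2R)-2,8-dimethyl-2-(4-methylpent-3-en-1-yl)chroman-6-yl]oxy}silane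
Product: 18 (2E)-5-[(2R)-2,8-dimethyl-6-(triisopropylsilyloxy)chroman-2-yl]-2-methylpent-2-en-1-ol
Conditions: SeO2 (0.3 equiv), t-BuOOH (3 equiv), salicylic acid (cat.), CH2Cl2, 0 °C→rt
Reagents that add atoms: selenium dioxide (catalytic oxygen-transfer agent), O=[Se]=O; tert-butyl hydroperoxide (terminal oxidant), CC(C)(C)OO
Why: Catalytic Riley allylic oxidation (ene reaction, then [2,3]-sigmatropic shift) attacks the (E)-methyl group of a gem-dimethyl alkene terminus, so C5' is oxygenated with E geometry while the benzylic and aryl-methyl positions stay untouched at room temperature.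

Step 11
Reactants: 18 (2E)-5-[(2R)-2,8-dimethyl-6-(triisopropylsilyloxy)chroman-2-yl]-2-methylpent-2-en-1-ol
Product: 19 {[(2R)-2-[(3E)-5-bromo-4-methylpent-3-en-1-yl]-2,8-dimethylchroman-6-yl]oxy}triisopropylsilane
Conditions: CBr4, PPh3, CH2Cl2, −20→0 °C; used without storage
Reagents that add atoms: carbon tetrabromide, BrC(Br)(Br)Br
Why: The Appel reaction converts the primary allylic alcohol to the bromide under neutral conditions without allylic transposition or E/Z erosion.

Step 12
Reactants: 20 propanal; 21 1,1-bis(phenylsulfonyl)ethene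
Product: 22 (2S)-2-methyl-4,4-bis(phenylsulfonyl)butanal
Conditions: 20 (3 equiv), (R)-α,α-bis[3,5-bis(trifluoromethyl)phenyl]prolinol TMS ether (10 mol %), CHCl3, 0 °C; used crude
Reagents that add atoms: none
Why: In this enamine-catalysed asymmetric Michael addition the (R)-diarylprolinol silyl ether forms the E-enamine of propanal and shields one face, so the vinyl bis-sulfone should add to the open face and set C8' as (S), the mirror of the (2R) sense that the (S)-catalyst gives in related additions.

Step 13
Reactants: 22 (2S)-2-methyl-4,4-bis(phenylsulfonyl)butanal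
Product: 24 (5S)-5-methyl-7,7-bis(phenylsulfonyl)hept-1-en-4-ol (C4 epimers), via homoallyl pinacol borate 23 (not isolated)
Conditions: allylB(pin) (1.5 equiv), CH2Cl2, rt; aq. NaHCO3 work-up
Reagents that add atoms: allylboronic acid pinacol ester, C=CCB1OC(C)(C)C(C)(C)O1
Why: Uncatalysed allylboration through a six-membered transition state is neutral, so neither the α-stereocentre nor the acidic bis-sulfone C–H is disturbed, and the new C9' carbinol centre forms as an epimer mixture that step 17 erases.

Step 14
Reactants: 24 (5S)-5-methyl-7,7-bis(phenylsulfonyl)hept-1-en-4-ol (C4 epimers)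
Product: 25 (6S)-2,6-dimethyl-8,8-bis(phenylsulfonyl)oct-2-en-5-ol (C5 epimers)
Conditions: 2-methylbut-2-ene (excess), Grubbs II catalyst (3 mol %), CH2Cl2, 35 °C
Reagents that add atoms: 2-methylbut-2-ene, CC=C(C)C
Why: Olefin cross-metathesis with excess 2-methylbut-2-ene turns the allyl group into the prenyl terminus (C10'–C12') and avoids the α-versus-γ problem of a direct prenyl-metal addition.

Step 15
Reactants: 19 {[(2R)-2-[(3E)-5-bromo-4-methylpent-3-en-1-yl]-2,8-dimethylchroman-6-yl]oxy}triisopropylsilane; 25 (6S)-2,6-dimethyl-8,8-bis(phenylsulfonyl)oct-2-en-5-ol (C5 epimers)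
Product: 27 (6S,10E)-13-[(2R)-2,8-dimethyl-6-(triisopropylsilyloxy)chroman-2-yl]-2,6,10-trimethyl-8,8-bis(phenylsulfonyl)trideca-2,10-dien-5-ol (C5 epimers), via sodium carbanion 26 (not isolated)
Conditions: 25 (1.2 equiv), NaH (1.2 equiv), DMF–THF, 0 °C; then 19, 0 °C→rt
Reagents that add atoms: none
Why: In this C-alkylation of a sulfone-stabilised carbanion one equivalent of NaH removes only the bis-sulfonyl C–H (far more acidic than the hydroxyl), and SN2 attack on the primary allylic bromide forms C5'–C6' with the E alkene retained.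

Step 16
Reactants: 27 (6S,10E)-13-[(2R)-2,8-dimethyl-6-(triisopropylsilyloxy)chroman-2-yl]-2,6,10-trimethyl-8,8-bis(phenylsulfonyl)trideca-2,10-dien-5-ol (C5 epimers)
Product: 28 (6S,10E)-13-[(2R)-2,8-dimethyl-6-(triisopropylsilyloxy)chroman-2-yl]-2,6,10-trimethyltrideca-2,10-dien-5-ol (C5 epimers)
Conditions: 6% Na(Hg), Na2HPO4, MeOH–THF, −20→0 °C
Reagents that add atoms: none
Why: Reductive desulfonylation by electron transfer from sodium amalgam in buffered methanol cleaves both C–S bonds to leave C6' as CH2; the sulfones are homoallylic to C3'=C4', so no alkene migration is expected, and the aryl silyl ether and the isolated alkenes are inert.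

Step 17
Reactants: 28 (6S,10E)-13-[(2R)-2,8-dimethyl-6-(triisopropylsilyloxy)chroman-2-yl]-2,6,10-trimethyltrideca-2,10-dien-5-ol (C5 epimers)
Product: 29 (6S,10E)-13-[(2R)-2,8-dimethyl-6-(triisopropylsilyloxy)chroman-2-yl]-2,6,10-trimethyltrideca-2,10-dien-5-one
Conditions: Dess–Martin periodinane, NaHCO3, CH2Cl2, 0 °C→rt
Reagents that add atoms: none
Why: Bicarbonate-buffered Dess–Martin oxidation converts both C9' carbinol epimers into the single ketone without epimerising C8' or moving the β,γ-alkene into conjugation.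

Step 18
Reactants: 29 (6S,10E)-13-[(2R)-2,8-dimethyl-6-(triisopropylsilyloxy)chroman-2-yl]-2,6,10-trimethyltrideca-2,10-dien-5-one
Product: 30 (6S,10E)-13-[(2R)-6-hydroxy-2,8-dimethylchroman-2-yl]-2,6,10-trimethyltrideca-2,10-dien-5-one (CNP0280076.1)
Conditions: TBAF–AcOH (1:1), THF, 0 °C
Reagents that add atoms: none
Why: Acetic-acid-buffered fluoride cleaves the aryl silyl ether near neutrality, which spares the epimerisable C8' centre and the β,γ-unsaturated ketone and releases the target.

Compound list
1 | (R)-(−)-linalool | CC(C)=CCC[C@@](C)(O)C=C | starting material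
2 | (R)-triethyl[(3,7-dimethylocta-1,6-dien-3-yl)oxy]silane | CC(C)=CCC[C@@](C)(O[Si](CC)(CC)CC)C=C | intermediate
3 | 9-[(3S)-3,7-dimethyl-3-(triethylsilyloxy)oct-6-en-1-yl]-9-borabicyclo[3.3.1]nonane (same spatial arrangement as 2; descriptor changes by priority only; not isolated) | CC(C)=CCC[C@@](C)(O[Si](CC)(CC)CC)CCB1C2CCCC1CCC2 | intermediate
4 | (3R)-3,7-dimethyl-3-(triethylsilyloxy)oct-6-en-1-ol | CC(C)=CCC[C@@](C)(O[Si](CC)(CC)CC)CCO | intermediate
5 | (3R)-3,7-dimethyl-3-(triethylsilyloxy)oct-6-en-1-yl 4-methylbenzenesulfonate | CC(C)=CCC[C@@](C)(O[Si](CC)(CC)CC)CCOS(=O)(=O)c1ccc(C)cc1 | intermediate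
6 | (R)-triethyl[(5,9-dimethyldec-8-en-1-yn-5-yl)oxy]silane | CC(C)=CCC[C@@](C)(O[Si](CC)(CC)CC)CCC#C | intermediate
7 | (R)-5,9-dimethyldec-8-en-1-yn-5-ol | CC(C)=CCC[C@@](C)(O)CCC#C | intermediate
8 | 2-bromopropene | CC(Br)=C | starting material
9 | chromium hexacarbonyl | O=C=[Cr](=C=O)(=C=O)(=C=O)(=C=O)=C=O | starting material
10 | isopropenyllithium (not isolated) | [Li]C(C)=C | intermediate
11 | lithium pentacarbonyl(1-oxido-2-methylprop-2-enylidene)chromate (not isolated) | [Li+].CC(=C)C([O-])=[Cr](=C=O)(=C=O)(=C=O)(=C=O)=C=O | intermediate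
12 | tetramethylammonium pentacarbonyl(1-oxido-2-methylprop-2-enylidene)chromate | C[N+](C)(C)C.CC(=C)C([O-])=[Cr](=C=O)(=C=O)(=C=O)(=C=O)=C=O | intermediate
13 | pentacarbonyl[isopropenyl(pivaloyloxy)carbene]chromium(0) (not isolated) | CC(=C)C(OC(=O)C(C)(C)C)=[Cr](=C=O)(=C=O)(=C=O)(=C=O)=C=O | intermediate
14 | pentacarbonyl{isopropenyl[(R)-5,9-dimethyldec-8-en-1-yn-5-yloxy]carbene}chromium(0) | CC(C)=CCC[C@](C)(CCC#C)OC(=[Cr](=C=O)(=C=O)(=C=O)(=C=O)=C=O)C(C)=C | intermediate
15 | tricarbonyl[η6-(R)-2,8-dimethyl-2-(4-methylpent-3-en-1-yl)chroman-6-ol]chromium(0) (Cr(CO)3 bound to the benzene ring; written as two fragments; not isolated) | CC(C)=CCC[C@]1(C)CCc2cc(O)cc(C)c2O1.O=C=[Cr](=C=O)=C=O | intermediate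
16 | (R)-2,8-dimethyl-2-(4-methylpent-3-en-1-yl)chroman-6-ol | CC(C)=CCC[C@]1(C)CCc2cc(O)cc(C)c2O1 | intermediate
17 | triisopropyl{[(2R)-2,8-dimethyl-2-(4-methylpent-3-en-1-yl)chroman-6-yl]oxy}silane | CC(C)=CCC[C@]1(C)CCc2cc(O[Si](C(C)C)(C(C)C)C(C)C)cc(C)c2O1 | intermediate
18 | (2E)-5-[(2R)-2,8-dimethyl-6-(triisopropylsilyloxy)chroman-2-yl]-2-methylpent-2-en-1-ol | OC/C(C)=C/CC[C@]1(C)CCc2cc(O[Si](C(C)C)(C(C)C)C(C)C)cc(C)c2O1 | intermediate
19 | {[(2R)-2-[(3E)-5-bromo-4-methylpent-3-en-1-yl]-2,8-dimethylchroman-6-yl]oxy}triisopropylsilane | BrC/C(C)=C/CC[C@]1(C)CCc2cc(O[Si](C(C)C)(C(C)C)C(C)C)cc(C)c2O1 | intermediate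
20 | propanal | CCC=O | starting material
21 | 1,1-bis(phenylsulfonyl)ethene | C=C(S(=O)(=O)c1ccccc1)S(=O)(=O)c1ccccc1 | starting material
22 | (2S)-2-methyl-4,4-bis(phenylsulfonyl)butanal | O=C[C@@H](C)CC(S(=O)(=O)c1ccccc1)S(=O)(=O)c1ccccc1 | intermediate
23 | 2-{[(5S)-5-methyl-7,7-bis(phenylsulfonyl)hept-1-en-4-yl]oxy}-4,4,5,5-tetramethyl-1,3,2-dioxaborolane (C4 epimers; not isolated) | C=CCC(OB1OC(C)(C)C(C)(C)O1)[C@@H](C)CC(S(=O)(=O)c1ccccc1)S(=O)(=O)c1ccccc1 | intermediate
24 | (5S)-5-methyl-7,7-bis(phenylsulfonyl)hept-1-en-4-ol (C4 epimers) | C=CCC(O)[C@@H](C)CC(S(=O)(=O)c1ccccc1)S(=O)(=O)c1ccccc1 | intermediate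
25 | (6S)-2,6-dimethyl-8,8-bis(phenylsulfonyl)oct-2-en-5-ol (C5 epimers) | CC(C)=CCC(O)[C@@H](C)CC(S(=O)(=O)c1ccccc1)S(=O)(=O)c1ccccc1 | intermediate
26 | sodium salt of 25, carbanion at C8 (not isolated) | [Na+].CC(C)=CCC(O)[C@@H](C)C[C-](S(=O)(=O)c1ccccc1)S(=O)(=O)c1ccccc1 | intermediate
27 | (6S,10E)-13-[(2R)-2,8-dimethyl-6-(triisopropylsilyloxy)chroman-2-yl]-2,6,10-trimethyl-8,8-bis(phenylsulfonyl)trideca-2,10-dien-5-ol (C5 epimers) | CC(C)=CCC(O)[C@@H](C)CC(C/C(C)=C/CC[C@]1(C)CCc2cc(O[Si](C(C)C)(C(C)C)C(C)C)cc(C)c2O1)(S(=O)(=O)c1ccccc1)S(=O)(=O)c1ccccc1 | intermediate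
28 | (6S,10E)-13-[(2R)-2,8-dimethyl-6-(triisopropylsilyloxy)chroman-2-yl]-2,6,10-trimethyltrideca-2,10-dien-5-ol (C5 epimers) | CC(C)=CCC(O)[C@@H](C)CCC/C(C)=C/CC[C@]1(C)CCc2cc(O[Si](C(C)C)(C(C)C)C(C)C)cc(C)c2O1 | intermediate
29 | (6S,10E)-13-[(2R)-2,8-dimethyl-6-(triisopropylsilyloxy)chroman-2-yl]-2,6,10-trimethyltrideca-2,10-dien-5-one | CC(C)=CCC(=O)[C@@H](C)CCC/C(C)=C/CC[C@]1(C)CCc2cc(O[Si](C(C)C)(C(C)C)C(C)C)cc(C)c2O1 | intermediate
30 | (6S,10E)-13-[(2R)-6-hydroxy-2,8-dimethylchroman-2-yl]-2,6,10-trimethyltrideca-2,10-dien-5-one (CNP0280076.1) | CC(C)=CCC(=O)[C@@H](C)CCC/C(C)=C/CC[C@]1(C)CCc2cc(O)cc(C)c2O1 | target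

Total step count: 18. Longest linear sequence: 14 steps (steps 1–5, 7–11 and 15–18); steps 6 and 12–14 are side branches.

Steps most likely to fail

Step 7 (bears the label). The hindered tertiary hydroxyl may add to the carbene carbon of 13 more slowly than 13 decays, or the tertiary O–C2 bond of 14 may ionise and eliminate during formation and filtration. The fallback uses known chemistry and leaves the carbene route; it sets out from 1 and comes back at 16. 4-Methoxy-2-methylaniline is iodinated ortho to nitrogen (ICl, AcOH) to 2-iodo-4-methoxy-6-methylaniline F1, and Sandmeyer bromination (t-BuONO, CuBr2, MeCN) gives 2-bromo-1-iodo-5-methoxy-3-methylbenzene F2. Hydroboration of 1 with 9-BBN and B-alkyl Suzuki–Miyaura coupling at the C–I bond of F2 (PdCl2(dppf), K3PO4, THF–DMF–H2O) should give (3R)-1-(2-bromo-5-methoxy-3-methylphenyl)-3,7-dimethyloct-6-en-3-ol F3. Palladium-catalysed intramolecular aryl etherification of the tertiary alcohol (Pd(OAc)2, bulky di-tert-butylbiarylphosphine, Cs2CO3, toluene, 80 °C) closes O1–C8a with C2 untouched to give (2R)-6-methoxy-2,8-dimethyl-2-(4-methylpent-3-en-1-yl)chroman F4. Thiolate demethylation (NaSEt, DMF, 110 °C) then delivers 16.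

Step 8. After alkyne insertion the vinylcarbene may be diverted before or after CO insertion into four- or five-membered-ring products, the tertiary O–C2 bond may heterolyse at 60 °C, or the phenol may be over-oxidised during demetallation. The fallback replaces the benzannulation by a Heck entry to the same aryl bromide; it sets out from 1 and comes back at 16. Heck arylation of the vinyl group of 1 at the C–I bond of F2 (Pd(OAc)2, Et3N, DMF, 80 °C) should give (1E,3R)-1-(2-bromo-5-methoxy-3-methylphenyl)-3,7-dimethylocta-1,6-dien-3-ol F5. Diimide (o-nitrobenzenesulfonylhydrazide, Et3N) should saturate the disubstituted styrenyl alkene in preference to the trisubstituted one and leave the aryl bromide intact, giving F3. F3 is then cyclised to F4 and demethylated to 16 as described for step 7.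

Step 10. The oxidation may stall at low conversion, run on to the enal, or attack the electron-rich chroman at its benzylic positions. The fallback rebuilds the alkene instead of oxidising it; it sets out from 17 and comes back at 18. Lemieux–Johnson cleavage of the trisubstituted alkene (OsO4 cat., NaIO4, 2,6-lutidine, dioxane–H2O) gives 3-[(2S)-2,8-dimethyl-6-(triisopropylsilyloxy)chroman-2-yl]propanal F6 (same geometry at C2; the descriptor changes by priority only). Wittig olefination with ethyl 2-(triphenylphosphoranylidene)propanoate (toluene, 80 °C) should give the E-enoate, ethyl (2E)-5-[(2R)-2,8-dimethyl-6-(triisopropylsilyloxy)chroman-2-yl]-2-methylpent-2-enoate F7. DIBAL-H reduction (CH2Cl2, −78 °C) then gives 18.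

Further compounds
F1 | step 7 | 2-iodo-4-methoxy-6-methylaniline | COc1cc(C)c(N)c(I)c1
F2 | step 7 | 2-bromo-1-iodo-5-methoxy-3-methylbenzene | COc1cc(C)c(Br)c(I)c1
F3 | step 7 | (3R)-1-(2-bromo-5-methoxy-3-methylphenyl)-3,7-dimethyloct-6-en-3-ol | CC(C)=CCC[C@@](C)(O)CCc1cc(OC)cc(C)c1Br
F4 | step 7 | (2R)-6-methoxy-2,8-dimethyl-2-(4-methylpent-3-en-1-yl)chroman | CC(C)=CCC[C@]1(C)CCc2cc(OC)cc(C)c2O1
F5 | step 8 | (1E,3R)-1-(2-bromo-5-methoxy-3-methylphenyl)-3,7-dimethylocta-1,6-dien-3-ol | CC(C)=CCC[C@@](C)(O)/C=C/c1cc(OC)cc(C)c1Br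
F6 | step 10 | 3-[(2S)-2,8-dimethyl-6-(triisopropylsilyloxy)chroman-2-yl]propanal | O=CCC[C@]1(C)CCc2cc(O[Si](C(C)C)(C(C)C)C(C)C)cc(C)c2O1
F7 | step 10 | ethyl (2E)-5-[(2R)-2,8-dimethyl-6-(triisopropylsilyloxy)chroman-2-yl]-2-methylpent-2-enoate | CCOC(=O)/C(C)=C/CC[C@]1(C)CCc2cc(O[Si](C(C)C)(C(C)C)C(C)C)cc(C)c2O1
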